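The target is cut at the methylene bridge into an achiral 8-acyl-2H-chromene (ring A plus pyran ring O1–C2–C3=C4–C4a–C8a) and an (S)-configured dearomatized acylphloroglucinol. The pyran ring is closed at C2–C3: photoredox decarboxylation of an aryloxyisobutyric acid, placed on the oxygen next to the acyl group, gives a tertiary α-aryloxy radical that adds 6-endo-dig to the terminus of an ortho ethynyl group. This exploits C2 as a fully substituted, oxygen-bearing carbon (stabilized tertiary radical) and C3=C4 as a styrenic alkene bound through C4 to the arene (a masked aryl alkyne). The quaternary stereocenter comes from an asymmetric dearomative prenylation; a Mannich/ortho-quinone methide coupling joins the halves.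

Key step: step 5

Remark: compounds 1 and 9 are taken as catalogue chemicals.
Remark: the (R,R) ligand in step 8 is assumed to deliver the (S) quaternary carbon; the sense of induction has to be verified on the first run, and the (S,S) ligand is used without other change if it is reversed.

Step 1
Reactants: 1 2-methyl-1-(2,4,6-trihydroxyphenyl)propan-1-one
Product: 2 1-[2-hydroxy-4,6-bis(methoxymethoxy)phenyl]-2-methylpropan-1-one
Conditions: MOMCl (2.2 equiv), iPr2NEt, CH2Cl2, 0 °C to rt
Reagents that add atoms: chloromethyl methyl ether (MOMCl), COCCl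
Why: O-alkylation (MOM protection) should stop after two ethers because the last hydroxyl is hydrogen-bonded to the ketone and is the least nucleophilic.

Step 2
Reactants: 2 1-[2-hydroxy-4,6-bis(methoxymethoxy)phenyl]-2-methylpropan-1-one
Product: 3 1-[2-hydroxy-3-iodo-4,6-bis(methoxymethoxy)phenyl]-2-methylpropan-1-one
Conditions: NIS (1.05 equiv), DMF, 0 °C, dark
Reagents that add atoms: N-iodosuccinimide, O=C1CCC(=O)N1I
Why: Electrophilic aromatic iodination is expected ortho to the free phenol, at the carbon between OH and OMOM, which is less hindered than the carbon between two OMOM groups, as is usual for 2-hydroxy-4,6-dialkoxyaryl ketones.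

Step 3
Reactants: 3 1-[2-hydroxy-3-iodo-4,6-bis(methoxymethoxy)phenyl]-2-methylpropan-1-one
Product: 4 2-[2-iodo-3,5-bis(methoxymethoxy)-6-(2-methylpropanoyl)phenoxy]-2-methylpropanoic acid
Conditions: acetone, CHCl3, NaOH (powder), 0 °C to 40 °C; then dilute HCl to pH 3, 0 °C
Reagents that add atoms: acetone, CC(C)=O; chloroform, ClC(Cl)Cl; sodium hydroxide, [Na+].[OH-]
Why: In the Bargellini reaction trichloromethide adds to acetone, the phenoxide opens the resulting gem-dichloroepoxide at its tertiary carbon and the acyl chloride is hydrolysed, which places the O–C(CH3)2–CO2H unit on the oxygen next to the acyl group.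

Step 4
Reactants: 4 2-[2-iodo-3,5-bis(methoxymethoxy)-6-(2-methylpropanoyl)phenoxy]-2-methylpropanoic acid
Product: 6 2-[2-ethynyl-3,5-bis(methoxymethoxy)-6-(2-methylpropanoyl)phenoxy]-2-methylpropanoic acid, via trimethylsilyl alkyne acid 5 (not isolated)
Conditions: Me3SiC≡CH, Pd(PPh3)2Cl2 (5 mol %), CuI (10 mol %), Et3N, THF, 60 °C; concentrate; then K2CO3, MeOH, rt; mild acidic work-up
Reagents that add atoms: ethynyltrimethylsilane, C#C[Si](C)(C)C
Why: Sonogashira coupling of the aryl iodide followed by base-catalysed methanolysis of the C–Si bond should give the terminal alkyne, with the carboxylate as a spectator.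

Step 5
Reactants: 6 2-[2-ethynyl-3,5-bis(methoxymethoxy)-6-(2-methylpropanoyl)phenoxy]-2-methylpropanoic acid
Product: 7 1-[5,7-bis(methoxymethoxy)-2,2-dimethyl-2H-chromen-8-yl]-2-methylpropan-1-one
Conditions: [Ir(dF(CF3)ppy)2(dtbbpy)]PF6 (1 mol %), Cs2CO3 (0.5 equiv), DMF–H2O (20:1, 0.02 M), 450 nm LEDs, rt, argon
Reagents that add atoms: none
Why: The excited trivalent iridium complex oxidizes the carboxylate, loss of CO2 leaves the tertiary α-aryloxy radical at the future C2, this radical attacks the unsubstituted alkyne terminus (future C3), and the resulting α-aryl vinyl radical at C4 is reduced by divalent iridium and protonated (or takes a hydrogen atom from the medium), so that the C3=C4 double bond appears directly at the chromene oxidation level. The closest known reaction types are the photoredox decarboxylative Giese-type hydroalkylation of terminal aryl alkynes with α-oxy acids and the classical decarboxylative radical cyclizations onto alkynes. The pyran ring closes in the 6-endo-dig mode. No stereocenter is formed. The step needs 6-endo over 5-exo-dig attack, which the terminal alkyne should secure: the CH terminus is open to the bulky tertiary radical and leads to an aryl-conjugated vinyl radical, whereas 5-exo attack would hit the ring-bound carbon and give an unstabilized radical. Which oxygen carries the radical precursor was fixed in steps 1 to 3.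

Step 6
Reactants: 7 1-[5,7-bis(methoxymethoxy)-2,2-dimethyl-2H-chromen-8-yl]-2-methylpropan-1-one
Product: 8 1-(5,7-dihydroxy-2,2-dimethyl-2H-chromen-8-yl)-2-methylpropan-1-one
Conditions: HCl (3 M), MeOH, 40 °C
Reagents that add atoms: none
Why: Acid-catalysed methanolysis of the two MOM acetals should free both phenols, and a 2,2-dimethylchromene on an acyl-deactivated ring is expected to tolerate dilute methanolic HCl.

Step 7
Reactants: 9 2-methylbenzene-1,3,5-triol
Product: 10 2-methyl-1-(2,4,6-trihydroxy-3-methylphenyl)propan-1-one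
Conditions: iPrCOCl (1.1 equiv), AlCl3 (3.5 equiv), PhNO2–CH2Cl2, 0 °C to 50 °C; aqueous HCl work-up
Reagents that add atoms: 2-methylpropanoyl chloride, CC(C)C(=O)Cl
Why: Friedel–Crafts acylation can give only one product because the two free ring positions of 9 are equivalent, and the first acyl group deactivates the ring toward a second acylation.

Step 8
Reactants: 10 2-methyl-1-(2,4,6-trihydroxy-3-methylphenyl)propan-1-one
Product: 11 (4S)-3,5-dihydroxy-4-methyl-4-(3-methylbut-2-en-1-yl)-2-(2-methylpropanoyl)cyclohexa-2,5-dien-1-one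
Conditions: methyl prenyl carbonate (1.05 equiv), Pd2(dba)3·CHCl3 (2.5 mol %), N,N′-[(1R,2R)-cyclohexane-1,2-diyl]bis[2-(diphenylphosphanyl)benzamide] (7.5 mol %), THF, 0 °C
Reagents that add atoms: methyl 3-methylbut-2-en-1-yl carbonate, COC(=O)OCC=C(C)C
Why: In this Tsuji–Trost asymmetric allylic alkylation run as a dearomatization, the phenoxide should attack the CH2 terminus of the π-prenyl palladium complex through its methyl-bearing ring carbon, the chiral ligand pocket differentiates the two faces of that carbon to set the (S) quaternary center, and O-prenyl ethers are re-ionized by zerovalent palladium so that the C-alkylated triketone accumulates.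

Step 9
Reactants: 8 1-(5,7-dihydroxy-2,2-dimethyl-2H-chromen-8-yl)-2-methylpropan-1-one; 11 (4S)-3,5-dihydroxy-4-methyl-4-(3-methylbut-2-en-1-yl)-2-(2-methylpropanoyl)cyclohexa-2,5-dien-1-one
Product: 14 (4S)-6-{[5,7-dihydroxy-2,2-dimethyl-8-(2-methylpropanoyl)-2H-chromen-6-yl]methyl}-3,5-dihydroxy-4-methyl-4-(3-methylbut-2-en-1-yl)-2-(2-methylpropanoyl)cyclohexa-2,5-dien-1-one, via Mannich base 12 (not isolated), via ortho-quinone methide 13 (not isolated)
Conditions: 8, [Me2N=CH2]I (1.05 equiv), MeCN, rt; then 11, iPr2NEt (1.2 equiv), 80 °C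
Reagents that add atoms: N,N-dimethylmethyleneiminium iodide, C=[N+](C)C.[I-]
Why: Mannich aminomethylation should occur at the only free ring CH of 8 (C6), thermal loss of dimethylamine then gives the ortho-quinone methide, and the enolized β-triketone 11 adds to it in a Michael reaction through its only CH carbon, leaving the quaternary stereocenter untouched.

Compound list
1 | 2-methyl-1-(2,4,6-trihydroxyphenyl)propan-1-one | CC(C)C(=O)c1c(O)cc(O)cc1O | starting material
2 | 1-[2-hydroxy-4,6-bis(methoxymethoxy)phenyl]-2-methylpropan-1-one | CC(C)C(=O)c1c(O)cc(OCOC)cc1OCOC | intermediate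
3 | 1-[2-hydroxy-3-iodo-4,6-bis(methoxymethoxy)phenyl]-2-methylpropan-1-one | CC(C)C(=O)c1c(O)c(I)c(OCOC)cc1OCOC | intermediate
4 | 2-[2-iodo-3,5-bis(methoxymethoxy)-6-(2-methylpropanoyl)phenoxy]-2-methylpropanoic acid | CC(C)C(=O)c1c(OC(C)(C)C(=O)O)c(I)c(OCOC)cc1OCOC | intermediate
5 | 2-[3,5-bis(methoxymethoxy)-2-(2-methylpropanoyl)-6-[(trimethylsilyl)ethynyl]phenoxy]-2-methylpropanoic acid (not isolated) | CC(C)C(=O)c1c(OC(C)(C)C(=O)O)c(C#C[Si](C)(C)C)c(OCOC)cc1OCOC | intermediate
6 | 2-[2-ethynyl-3,5-bis(methoxymethoxy)-6-(2-methylpropanoyl)phenoxy]-2-methylpropanoic acid | CC(C)C(=O)c1c(OC(C)(C)C(=O)O)c(C#C)c(OCOC)cc1OCOC | intermediate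
7 | 1-[5,7-bis(methoxymethoxy)-2,2-dimethyl-2H-chromen-8-yl]-2-methylpropan-1-one | CC(C)C(=O)c1c(OCOC)cc(OCOC)c2C=CC(C)(C)Oc12 | intermediate
8 | 1-(5,7-dihydroxy-2,2-dimethyl-2H-chromen-8-yl)-2-methylpropan-1-one | CC(C)C(=O)c1c(O)cc(O)c2C=CC(C)(C)Oc12 | intermediate
9 | 2-methylbenzene-1,3,5-triol | Cc1c(O)cc(O)cc1O | starting material
10 | 2-methyl-1-(2,4,6-trihydroxy-3-methylphenyl)propan-1-one | CC(C)C(=O)c1c(O)cc(O)c(C)c1O | intermediate
11 | (4S)-3,5-dihydroxy-4-methyl-4-(3-methylbut-2-en-1-yl)-2-(2-methylpropanoyl)cyclohexa-2,5-dien-1-one | CC(C)=CC[C@@]1(C)C(O)=CC(=O)C(C(=O)C(C)C)=C1O | intermediate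
12 | 1-{6-[(dimethylamino)methyl]-5,7-dihydroxy-2,2-dimethyl-2H-chromen-8-yl}-2-methylpropan-1-one (Mannich base, not isolated) | CC(C)C(=O)c1c(O)c(CN(C)C)c(O)c2C=CC(C)(C)Oc12 | intermediate
13 | 7-hydroxy-2,2-dimethyl-6-methylidene-8-(2-methylpropanoyl)-2H-chromen-5(6H)-one (ortho-quinone methide, not isolated) | CC(C)C(=O)C1=C(O)C(=C)C(=O)C2=C1OC(C)(C)C=C2 | intermediate
14 | (4S)-6-{[5,7-dihydroxy-2,2-dimethyl-8-(2-methylpropanoyl)-2H-chromen-6-yl]methyl}-3,5-dihydroxy-4-methyl-4-(3-methylbut-2-en-1-yl)-2-(2-methylpropanoyl)cyclohexa-2,5-dien-1-one | CC(C)=CC[C@@]1(C)C(O)=C(Cc2c(O)c3c(c(C(=O)C(C)C)c2O)OC(C)(C)C=C3)C(=O)C(C(=O)C(C)C)=C1O | target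

Total step count: 9. Longest linear sequence: 7 steps (steps 1, 2, 3, 4, 5, 6 and 9).

Steps most likely to fail

Step 5. The tertiary radical may attack the ring-bound alkyne carbon (5-exo-dig), may be quenched before it cyclizes (plain protodecarboxylation), or the vinyl radical may abstract hydrogen from a neighbouring MOM group and start decomposition. The fallback sets out from 4 and returns at 7, and it still closes the ring at C2–C3. Suzuki–Miyaura coupling of 4 with potassium vinyltrifluoroborate (PdCl2(dppf), Cs2CO3, THF–H2O, 70 °C) should give 2-[2-ethenyl-3,5-bis(methoxymethoxy)-6-(2-methylpropanoyl)phenoxy]-2-methylpropanoic acid F1. Photoredox decarboxylation of F1 with the same iridium catalyst and 2,4,6-triisopropylbenzenethiol (10 mol %) as hydrogen-atom donor is a Giese-type hydroalkylation of a styrene; the radical should add 6-endo-trig because only this mode gives a benzylic radical, leading to 1-[5,7-bis(methoxymethoxy)-2,2-dimethyl-3,4-dihydro-2H-chromen-8-yl]-2-methylpropan-1-one F2. Dehydrogenation of F2 with DDQ (1,4-dioxane, 90 °C), the classical route from 2,2-dimethylchromans to chromenes, should then give 7.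

Step 8. Prenylation may take place at the unsubstituted ring carbon (with rearomatization) or at oxygen instead of the methyl-bearing carbon, and the ligand may discriminate the two faces poorly. The fallback sets out from 10 and returns at 11. Alkoxide-mediated dearomative prenylation (prenyl bromide, NaOMe, MeOH, 0 °C), under conditions where acylphloroglucinols are known to undergo geminal dialkylation at an already alkylated carbon, should give racemic 3,5-dihydroxy-4-methyl-4-(3-methylbut-2-en-1-yl)-2-(2-methylpropanoyl)cyclohexa-2,5-dien-1-one F3. Preparative chromatography on a chiral stationary phase (amylose tris(3,5-dimethylphenylcarbamate), hexane–iPrOH with 0.1 % CF3CO2H) should separate 11 from (4R)-3,5-dihydroxy-4-methyl-4-(3-methylbut-2-en-1-yl)-2-(2-methylpropanoyl)cyclohexa-2,5-dien-1-one F4, which is set aside.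

Step 3. The phenoxide of 3 is hydrogen-bonded to the ketone and flanked by iodine and the acyl group, so its attack on the gem-dichloroepoxide may be too slow and the haloform chemistry may consume the reagents. The fallback sets out from 3 and returns at 6; it changes the order so that the slim alkyne, not iodine, sits next to the phenol. Sonogashira coupling of 3 with ethynyltriisopropylsilane (Pd(PPh3)2Cl2, CuI, Et3N, THF, 50 °C) should give 1-[2-hydroxy-4,6-bis(methoxymethoxy)-3-[(triisopropylsilyl)ethynyl]phenyl]-2-methylpropan-1-one F5, the bulky silyl group suppressing benzofuran formation. The Bargellini reaction on F5 (acetone, CHCl3, NaOH) should give 2-[3,5-bis(methoxymethoxy)-2-(2-methylpropanoyl)-6-[(triisopropylsilyl)ethynyl]phenoxy]-2-methylpropanoic acid F6, and Bu4NF in THF removes the silyl group to give 6.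

Further compounds
F1 | step 5 | 2-[2-ethenyl-3,5-bis(methoxymethoxy)-6-(2-methylpropanoyl)phenoxy]-2-methylpropanoic acid | CC(C)C(=O)c1c(OC(C)(C)C(=O)O)c(C=C)c(OCOC)cc1OCOC
F2 | step 5 | 1-[5,7-bis(methoxymethoxy)-2,2-dimethyl-3,4-dihydro-2H-chromen-8-yl]-2-methylpropan-1-one | CC(C)C(=O)c1c(OCOC)cc(OCOC)c2CCC(C)(C)Oc12
F3 | step 8 | racemic 3,5-dihydroxy-4-methyl-4-(3-methylbut-2-en-1-yl)-2-(2-methylpropanoyl)cyclohexa-2,5-dien-1-one | CC(C)=CCC1(C)C(O)=CC(=O)C(C(=O)C(C)C)=C1O
F4 | step 8 | (4R)-3,5-dihydroxy-4-methyl-4-(3-methylbut-2-en-1-yl)-2-(2-methylpropanoyl)cyclohexa-2,5-dien-1-one | CC(C)=CC[C@]1(C)C(O)=CC(=O)C(C(=O)C(C)C)=C1O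
F5 | step 3 | 1-[2-hydroxy-4,6-bis(methoxymethoxy)-3-[(triisopropylsilyl)ethynyl]phenyl]-2-methylpropan-1-one | CC(C)C(=O)c1c(O)c(C#C[Si](C(C)C)(C(C)C)C(C)C)c(OCOC)cc1OCOC
F6 | step 3 | 2-[3,5-bis(methoxymethoxy)-2-(2-methylpropanoyl)-6-[(triisopropylsilyl)ethynyl]phenoxy]-2-methylpropanoic acid | CC(C)C(=O)c1c(OC(C)(C)C(=O)O)c(C#C[Si](C(C)C)(C(C)C)C(C)C)c(OCOC)cc1OCOC
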